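The runs come from a simulation for an exercise; the scatter is artificial.

No rate constant is given, so we read two from the summer run and ask what the readings say about dissolved gas.

the same everywhere: gas phase 170 mM (held)

|  | substrate | remark | time |
|---|---|---|---|
| summer | 1.5 M | the very flask that is asked about, followed so far |  |
| midnight | 3 M | run made earlier |  |
| flask | 1.5 M |  | 40 min |

| run | time / min | target / % |
|---|---|---|
| summer | 1.00 | 0.3 |
| summer | 1.50 | 0.8 |
| summer | 2.50 | 5.2 |
| summer | 4.00 | 6.7 |
| summer | 8.00 | 12.0 |
| summer | 12.0 | 13.8 |
| midnight | 2.00 | 3.0 |
| midnight | 5.00 | 6.5 |
| midnight | 10.0 | 11.9 |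
| midnight | 15.0 | 14.8 |
| midnight | 20.0 | 20.0 |
| midnight | 30.0 | 20.4 |

(scatter of a reading: 1 percentage point)

1. the target standing at 40 min, as a percentage of the substrate charged
2. concentration of dissolved gas in solution at 40 min, in percent of saturation

- at the start none of the gas phase is in solution

The bench rule: with the gas phase held, dissolved gas stays constant, the reaction is pseudo-first-order in substrate, and the two charges trace one percent curve. But the midnight run needs 10.0 min for the level that summer reaches in 8.00 min, a ratio of 1.25. The rule's border is another ratio: summer's substrate is 8.82 times the saturation concentration, so uptake must keep replacing dissolved gas, and that needs a shortfall below saturation.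

Summer's slope up to 8.00 min runs ahead of the reading at 1.50 min by a lag of 0.967 min, which we take as the uptake time. After the lag, the reading at 4.00 min gives a rate constant of 0.0221 min⁻¹. Their product over saturation is the gas deficit per molar of substrate standing, 0.126 M⁻¹. At the start it gives deficits of 18.8 % for summer and 37.7 % for midnight, so summer should run 1.30 times as fast per substrate, close to the ratio read above.

We take midnight's level near 20.4 % as target lost as fast as it is made, with substrate still falling. Summer's substrate then stands at 41.3 % at 40 min, which puts dissolved gas at 92.2 % of saturation and target a little above midnight's level.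

The forecast says 19.5 % and 99 %: its target sits on a plateau, lower than our figure, and its dissolved gas stands higher than ours, holding that “gas consumption is negligible against transfer capacity”. The flask gives 23.7 % of target and dissolved gas at 88.0 % of saturation.

    substrate + dissolved gas → target (k = 0.150 M⁻¹ min⁻¹)
    dissolved gas + target → over-reacted product (k = 0.00620 M⁻¹ min⁻¹)
    dissolved gas → decomposed reagent (k = 0.0130 min⁻¹)
    gas phase ⇌ dissolved gas, rate k4*(csat - [dissolved gas]) (kL = 0.850 min⁻¹)
    target ⇌ isomer of the product (K = 19.0, k = 0.0470 min⁻¹)

With substrate at 44 %, the deficit rule gives 8.22 % against the flask's 12.0 %, and at that time the path from substrate uses dissolved gas 7.5 times as fast as the path to decomposed reagent. Read at 2.5 h, the same flask has 3.1 % of its substrate left, the rule gives 0.580 %, and the deficit found is 2.39 %.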